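The data were generated by integration with made-up constants, noise included.

If each unit of solid reagent removes at most one substrate, this flask's excess has a cap, so I started from that cap.

- blue: left-handed substrate 0.40 M; right-handed substrate 0.40 M; solid reagent 0.24 M; free catalyst 2 mM; the very flask that is asked about, followed so far
- flask: left-handed substrate 0.40 M; solid reagent 0.240 M; free catalyst 2.0 mM; right-handed substrate 0.40 M; time 2.5 min

- blue (time / s: right-handed substrate / %, left-handed substrate / %): 10.0: 49.7, 46.0; 15.0: 50.1, 43.6; 30.0: 49.3, 40.4; 60.0: 48.3, 38.7

(standard deviation of a reading: 0.5 percentage points)

1. whether the excess of right-handed substrate over left-handed substrate among what is left of the two reaches 80 % by 2.5 min (yes / no)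
2. the highest excess of right-handed substrate over left-handed substrate among what is left of the two up to 2.5 min

- free catalyst is single-handed; left-handed substrate and right-handed substrate are mirror images of each other, charged as a racemate, each of them at the stated concentration
- as a solid, counted per litre of solution: solid reagent
- at the start none of the solid reagent is in solution

The solid reagent, the limiting reagent here, came to 30.0 % of the two substrates together. Spent entirely on left-handed substrate, it would give an excess equal to that share divided by what remains of the charge. This reagent ceiling is 42.9 %, below the 80.0 % asked.

The readings tightened it. In the blue run, left-handed substrate fell ever more slowly, losing 1.7 percentage points between 30.0 s and 60.0 s. Had that last pace held to 2.5 min, it would stand at 33.6 %; against right-handed substrate held at its last reading, that gave 17.9 % from above. From below, the last reading showed 11.0 %, or 9.41 % after two standard deviations of scatter.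

The forecast, no with a top of 12.5 %, lay inside that bracket, expecting the excess “to level off around 12 %”.

The flask gave no, with a top of 10.6 %, which is a quarter of the reagent ceiling.

    free catalyst + left-handed substrate ⇌ catalyst intermediate A (K = 1.30 M⁻¹, k = 99.0 M⁻¹ s⁻¹)
    solid reagent ⇌ partner, rate k2*(cs2 - [partner]) while solid is left; crystals form when [partner] > cs2 (solubility = 0.270 M, k = 0.400 s⁻¹)
    2 partner → self-condensation product (k = 0.0960 M⁻¹ s⁻¹)
    partner + catalyst intermediate A → free catalyst + left-handed product (k = 52.0 M⁻¹ s⁻¹)
    left-handed substrate ⇌ right-handed substrate (k = 0.00450 s⁻¹)
    free catalyst + right-handed substrate ⇌ catalyst intermediate B (K = 1.50 M⁻¹, k = 220 M⁻¹ s⁻¹)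
    partner + catalyst intermediate B → free catalyst + right-handed product (k = 0.770 M⁻¹ s⁻¹)

In this flask, half of the turnover to left-handed product up to 2.5 min was done by 0.345 min, while the interchange of the two substrates, by that step alone, relaxes with a half-life of 1.28 min, a longer time. The excess in this flask was a passing one, under kinetic control: left-handed substrate stood at 39.0 % against 44.6 % right-handed at 2.50 min, and at 41.6 % against 41.6 % at 25.0 min.

A second flask, the same but charged with a quarter of the solid reagent, has a share of 7.50 % and so a ceiling of 8.11 %; its computed top was 3.58 %, under that ceiling.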